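The route rests on disconnecting the bond between C5 of the pyrrolo[2,3-d]pyrimidine and C1 of the guaiacyl ring, and on making that bond in the same operation that closes the pyrrole ring. The feature exploited is the contiguous N7–C6(aroyl)–C5(aryl) edge of the pyrrole: target C5 and C6 derive from the two alkyne carbons of an ynone attached to the 5-position of a pyrimidine, ortho to a trifluoroacetamide nitrogen (future N7). A Cacchi-type aminopalladation–reductive elimination with a protected 4-iodoguaiacol then forges N7–C6 and C5–aryl at once, with the regiochemistry fixed by the alkyne. Acid unmasks the uracil and both phenols last.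

Key step: step 7

Remark: the target has no stereocentre. In step 8 the pyrimidinyl methyl ethers are taken to be cleaved by chloride attack at the methyl carbon (alkyl–oxygen fission), so the C2 and C4 carbonyl oxygens stem from the starting aminopyrimidine and no reagent oxygen is incorporated.

Step 1
Reactants: 1 2,6-dimethoxypyrimidin-4-amine
Product: 2 5-iodo-2,6-dimethoxypyrimidin-4-amine
Conditions: NIS (1.05 equiv), MeCN, rt, dark
Reagents that add atoms: N-iodosuccinimide, O=C1CCC(=O)N1I
Why: Electrophilic aromatic iodination (SEAr); C5 is the only ring C–H of 1 and is strongly activated by the flanking amino and methoxy groups, so mono-iodination there should be clean.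

Step 2
Reactants: 3 4-(methoxymethoxy)benzaldehyde; 4 ethynylmagnesium bromide
Product: 5 1-[4-(methoxymethoxy)phenyl]prop-2-yn-1-ol (racemic)
Conditions: THF, 0 °C to rt; aqueous work-up
Reagents that add atoms: none
Why: Grignard 1,2-addition of the acetylide to the aldehyde; the carbinol centre forms racemic, which is immaterial because it is oxidised to the ketone in step 4.

Step 3
Reactants: 2 5-iodo-2,6-dimethoxypyrimidin-4-amine; 5 1-[4-(methoxymethoxy)phenyl]prop-2-yn-1-ol
Product: 6 3-(4-amino-2,6-dimethoxypyrimidin-5-yl)-1-[4-(methoxymethoxy)phenyl]prop-2-yn-1-ol (racemic)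
Conditions: PdCl2(PPh3)2 (3 mol %), CuI (5 mol %), Et3N, DMF, 50 °C, degassed
Reagents that add atoms: none
Why: Sonogashira coupling of the heteroaryl iodide with the terminal alkyne should tolerate the free amino and hydroxyl groups, as is usual for ortho-iodo arylamines, and the moderate temperature should avoid premature copper-mediated cyclisation.

Step 4
Reactants: 6 3-(4-amino-2,6-dimethoxypyrimidin-5-yl)-1-[4-(methoxymethoxy)phenyl]prop-2-yn-1-ol
Product: 7 3-(4-amino-2,6-dimethoxypyrimidin-5-yl)-1-[4-(methoxymethoxy)phenyl]prop-2-yn-1-one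
Conditions: activated MnO2 (15 equiv), CH2Cl2, rt
Reagents that add atoms: none
Why: MnO2 oxidation of a doubly activated (propargylic and benzylic) secondary alcohol should give the ynone chemoselectively beside the heteroarylamine; it removes the only stereocentre of the route.

Step 5
Reactants: 7 3-(4-amino-2,6-dimethoxypyrimidin-5-yl)-1-[4-(methoxymethoxy)phenyl]prop-2-yn-1-one
Product: 8 N-[2,6-dimethoxy-5-[3-[4-(methoxymethoxy)phenyl]-3-oxoprop-1-yn-1-yl]pyrimidin-4-yl]-2,2,2-trifluoroacetamide
Conditions: TFAA (1.5 equiv), 2,6-lutidine, CH2Cl2, −10 to 0 °C; cold aqueous work-up, used without chromatography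
Reagents that add atoms: trifluoroacetic anhydride, O=C(OC(=O)C(F)(F)F)C(F)(F)F
Why: N-acylation with the highly electrophilic anhydride should turn the weakly nucleophilic amino group into an acidic trifluoroacetamide (needed for aminopalladation and unable to condense with the ketone), while the hindered base cannot add to the ynone.

Step 6
Reactants: 9 4-iodo-2-methoxyphenol
Product: 10 4-iodo-2-methoxy-1-(methoxymethoxy)benzene
Conditions: MOMCl, iPr2NEt, CH2Cl2, 0 °C to rt
Reagents that add atoms: chloromethyl methyl ether, COCCl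
Why: O-alkylation of the phenol (methoxymethyl ether formation) should prevent phenoxide addition to the ynone in step 7 and gives a group that falls in the final acid step.

Step 7
Reactants: 8 N-[2,6-dimethoxy-5-[3-[4-(methoxymethoxy)phenyl]-3-oxoprop-1-yn-1-yl]pyrimidin-4-yl]-2,2,2-trifluoroacetamide; 10 4-iodo-2-methoxy-1-(methoxymethoxy)benzene (1.5 equiv)
Product: 12 [2,4-dimethoxy-5-[3-methoxy-4-(methoxymethoxy)phenyl]-7H-pyrrolo[2,3-d]pyrimidin-6-yl][4-(methoxymethoxy)phenyl]methanone, via N7-trifluoroacetyl pyrrolopyrimidine 11 (not isolated)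
Conditions: Pd(PPh3)4 (5 mol %), Cs2CO3 (3 equiv), anhydrous MeCN, 80 °C; then H2O work-up
Reagents that add atoms: none
Why: Oxidative addition of zerovalent palladium into the C–I bond of 10 gives an arylpalladium iodide (divalent palladium) that π-activates the alkyne of carbonate-deprotonated 8; anti-attack of the trifluoroacetamide nitrogen on the alkyne carbon bearing the ketone gives a σ-(pyrrol-3-yl)(aryl)palladium species, C–C reductive elimination forges the C5–aryl bond, and the labile N7-trifluoroacetyl group of 11 is then lost to carbonate and water. The closest known reaction type is the Cacchi aminopalladation–reductive elimination synthesis of 2,3-disubstituted indoles and azaindoles from ortho-alkynyl trifluoroacetamides and aryl halides. The pyrrole ring closes in the 5-endo-dig mode (N7–C6), and no stereocentre is formed. The regiochemistry cannot vary: the nitrogen can only reach the distal alkyne carbon (future C6), so the aryl group must go to the proximal carbon (future C5); the alternative syn-carbopalladation of the ynone, E/Z isomerisation through the palladium allenolate and C–N reductive elimination converges on the same product. The selectivity needed is arylative cyclisation over proto-cyclisation to the 5-unsubstituted pyrrole and over hydroarylation followed by amine–ketone condensation to a pyrido[2,3-d]pyrimidine; the acidic, non-condensing trifluoroacetamide, the anhydrous aprotic medium without a hydride source and the excess of 10 should secure it.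

Step 8
Reactants: 12 [2,4-dimethoxy-5-[3-methoxy-4-(methoxymethoxy)phenyl]-7H-pyrrolo[2,3-d]pyrimidin-6-yl][4-(methoxymethoxy)phenyl]methanone
Product: 13 rigidin C, 6-(4-hydroxybenzoyl)-5-(4-hydroxy-3-methoxyphenyl)-1H-pyrrolo[2,3-d]pyrimidine-2,4(3H,7H)-dione
Conditions: conc. HCl/MeOH (1:4), 65 °C
Reagents that add atoms: none
Why: Acid-mediated global deprotection: acetal exchange with methanol removes both methoxymethyl ethers (the formaldehyde unit is trapped as dimethoxymethane) and chloride dealkylation of the protonated imidate-type pyrimidinyl methyl ethers unmasks the 2,4-dione, while the aryl methyl ether should be inert to HCl at this temperature.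

Compound list
1 | 2,6-dimethoxypyrimidin-4-amine | COc1cc(N)nc(OC)n1 | starting material
2 | 5-iodo-2,6-dimethoxypyrimidin-4-amine | COc1nc(OC)nc(N)c1I | intermediate
3 | 4-(methoxymethoxy)benzaldehyde | COCOc1ccc(C=O)cc1 | starting material
4 | ethynylmagnesium bromide | C#C[Mg]Br | starting material
5 | 1-[4-(methoxymethoxy)phenyl]prop-2-yn-1-ol (racemic) | COCOc1ccc(C(O)C#C)cc1 | intermediate
6 | 3-(4-amino-2,6-dimethoxypyrimidin-5-yl)-1-[4-(methoxymethoxy)phenyl]prop-2-yn-1-ol (racemic) | COCOc1ccc(C(O)C#Cc2c(N)nc(OC)nc2OC)cc1 | intermediate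
7 | 3-(4-amino-2,6-dimethoxypyrimidin-5-yl)-1-[4-(methoxymethoxy)phenyl]prop-2-yn-1-one | COCOc1ccc(C(=O)C#Cc2c(N)nc(OC)nc2OC)cc1 | intermediate
8 | N-[2,6-dimethoxy-5-[3-[4-(methoxymethoxy)phenyl]-3-oxoprop-1-yn-1-yl]pyrimidin-4-yl]-2,2,2-trifluoroacetamide | COCOc1ccc(C(=O)C#Cc2c(NC(=O)C(F)(F)F)nc(OC)nc2OC)cc1 | intermediate
9 | 4-iodo-2-methoxyphenol | COc1cc(I)ccc1O | starting material
10 | 4-iodo-2-methoxy-1-(methoxymethoxy)benzene | COCOc1ccc(I)cc1OC | intermediate
11 | 2,2,2-trifluoro-1-[2,4-dimethoxy-6-[4-(methoxymethoxy)benzoyl]-5-[3-methoxy-4-(methoxymethoxy)phenyl]-7H-pyrrolo[2,3-d]pyrimidin-7-yl]ethanone (N7-trifluoroacetyl pyrrolopyrimidine, not isolated) | COCOc1ccc(C(=O)c2c(-c3ccc(OCOC)c(OC)c3)c3c(OC)nc(OC)nc3n2C(=O)C(F)(F)F)cc1 | intermediate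
12 | [2,4-dimethoxy-5-[3-methoxy-4-(methoxymethoxy)phenyl]-7H-pyrrolo[2,3-d]pyrimidin-6-yl][4-(methoxymethoxy)phenyl]methanone | COCOc1ccc(C(=O)c2[nH]c3nc(OC)nc(OC)c3c2-c2ccc(OCOC)c(OC)c2)cc1 | intermediate
13 | rigidin C | COc1cc(-c2c(C(=O)c3ccc(O)cc3)[nH]c3[nH]c(=O)[nH]c(=O)c23)ccc1O | target

Total step count: 8. Longest linear sequence: 6 (steps 1, 3, 4, 5, 7, 8; the branch through step 2 is equally long).

Steps most likely to fail

Step 7. The trifluoroacetamide anion may cyclise with protonolysis of the vinylpalladium bond before the aryl group is transferred, or the trifluoroacetyl group may be lost early so that the ynone is diverted by conjugate addition. The fallback sets out from 8 and comes back at 12, forming the same C5–aryl bond in a separate operation. Copper-catalysed cycloisomerisation of 8 (CuI, K3PO4, 1,4-dioxane, 100 °C) should give, with loss of the trifluoroacetyl group, the 5-unsubstituted [2,4-dimethoxy-7H-pyrrolo[2,3-d]pyrimidin-6-yl][4-(methoxymethoxy)phenyl]methanone F1. Electrophilic iodination at C5, the only free pyrrole position (NIS, DMF, rt), should give [5-iodo-2,4-dimethoxy-7H-pyrrolo[2,3-d]pyrimidin-6-yl][4-(methoxymethoxy)phenyl]methanone F2. Miyaura borylation of 10 (B2pin2, PdCl2(dppf), KOAc, 1,4-dioxane, 90 °C) should give 2-[3-methoxy-4-(methoxymethoxy)phenyl]-4,4,5,5-tetramethyl-1,3,2-dioxaborolane F3. Suzuki–Miyaura coupling of F2 with F3 (PdCl2(dppf), K2CO3, 1,4-dioxane/H2O, 90 °C) should then deliver 12.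

Step 5. Acylation of the weakly nucleophilic, flanked amino group may stay incomplete, and the trifluoroacetamide may be hydrolysed back during work-up. The fallback sets out from 7 and comes back at 12, replacing N-acylation by N-sulfonylation. Deprotonation of 7 and mesylation (LiHMDS, THF, −78 °C; MsCl) should give the hydrolytically robust N-[2,6-dimethoxy-5-[3-[4-(methoxymethoxy)phenyl]-3-oxoprop-1-yn-1-yl]pyrimidin-4-yl]methanesulfonamide F4. Arylative aminopalladation of F4 with 10 (Pd(PPh3)4, Cs2CO3, MeCN, 80 °C) should give the N7-methanesulfonyl pyrrolopyrimidine [7-(methanesulfonyl)-2,4-dimethoxy-5-[3-methoxy-4-(methoxymethoxy)phenyl]-7H-pyrrolo[2,3-d]pyrimidin-6-yl][4-(methoxymethoxy)phenyl]methanone F5. Its sulfonyl group on the acylpyrrole nitrogen should be removed with aq. NaOH in THF at rt to reach 12.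

Step 8. Dealkylation may stall at the 2-methoxy-4-oxo stage, and forcing it may erode the guaiacol methyl ether. The fallback sets out from 12 and comes back at 13 in two stages with a change of cleavage mechanism. Mild acetal cleavage (PPTS, MeOH, 50 °C) should give the bis-phenol [5-(4-hydroxy-3-methoxyphenyl)-2,4-dimethoxy-7H-pyrrolo[2,3-d]pyrimidin-6-yl](4-hydroxyphenyl)methanone F6 with the pyrimidine ethers intact. Iodotrimethylsilane made in situ (TMSCl, NaI, MeCN, rt to 40 °C; then MeOH/H2O) should then dealkylate the two imidate-type methyl ethers by iodide attack at methyl, much faster than the aryl methyl ether, giving 13.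

Further compounds
F1 | step 7 | [2,4-dimethoxy-7H-pyrrolo[2,3-d]pyrimidin-6-yl][4-(methoxymethoxy)phenyl]methanone | COCOc1ccc(C(=O)c2cc3c(OC)nc(OC)nc3[nH]2)cc1
F2 | step 7 | [5-iodo-2,4-dimethoxy-7H-pyrrolo[2,3-d]pyrimidin-6-yl][4-(methoxymethoxy)phenyl]methanone | COCOc1ccc(C(=O)c2[nH]c3nc(OC)nc(OC)c3c2I)cc1
F3 | step 7 | 2-[3-methoxy-4-(methoxymethoxy)phenyl]-4,4,5,5-tetramethyl-1,3,2-dioxaborolane | COCOc1ccc(B2OC(C)(C)C(C)(C)O2)cc1OC
F4 | step 5 | N-[2,6-dimethoxy-5-[3-[4-(methoxymethoxy)phenyl]-3-oxoprop-1-yn-1-yl]pyrimidin-4-yl]methanesulfonamide | COCOc1ccc(C(=O)C#Cc2c(NS(C)(=O)=O)nc(OC)nc2OC)cc1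
F5 | step 5 | [7-(methanesulfonyl)-2,4-dimethoxy-5-[3-methoxy-4-(methoxymethoxy)phenyl]-7H-pyrrolo[2,3-d]pyrimidin-6-yl][4-(methoxymethoxy)phenyl]methanone | COCOc1ccc(C(=O)c2c(-c3ccc(OCOC)c(OC)c3)c3c(OC)nc(OC)nc3n2S(C)(=O)=O)cc1
F6 | step 8 | [5-(4-hydroxy-3-methoxyphenyl)-2,4-dimethoxy-7H-pyrrolo[2,3-d]pyrimidin-6-yl](4-hydroxyphenyl)methanone | COc1cc(-c2c(C(=O)c3ccc(O)cc3)[nH]c3nc(OC)nc(OC)c23)ccc1O
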